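**Plan**

1. Locants used throughout: five-membered ring C1 (quaternary, Me)–C2–C3–C4 (OH, iPr)–C5 (H); seven-membered ring C1–C10 (O-angeloyl)–C9=C8(Me)–C7H2–C6 (O-anisoyl)–C5. β is the face of the C1 methyl.
2. Retrosynthesis: cut both ester C–O bonds, then C4–iPr (C4 ketone, masked as a ketal), and take C6–OH back to a C6 ketone/enol. C6–O and C8=C9 are 1,4-related across C7H2, so the C5=C6 enol form is a cyclohepta-1,4-diene, the retron of a divinylcyclopropane Cope rearrangement.
3. Cutting C1–C10 and C6–C7 (with a transient C6–C8 bond) gives a C6–C5=C1 cyclopentenyl carbenoid and the dienol ether C7=C8(Me)–C9=C10–OSi: a formal (4+3) onto a five-membered ring that already holds C1 and C5.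
4. Forward: the five-membered ring is bought as 2-bromo-3-methylcyclopentenone and C6 is attached as a diazoacetate (the ester is the activating group). The seven-membered ring is closed last by rhodium-catalysed cyclopropanation/Cope. The ester carbon is then excised (Curtius) to the C6 ketone, the ketal is opened for isopropyl addition, and the two acylations finish.
5. Stereochemistry: absolute configuration from the chiral rhodium catalyst (cyclopropane C6/C8), relayed to C1 and C10 by the boat Cope; C5 by protonation anti to the C1 methyl; C6 by thermodynamic dissolving-metal reduction; C4 by addition anti to the C1 methyl.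

Key step: step 5

Remark on the chemistry (assumption): with Rh2(R-DOSP)4 the 1,1-disubstituted diene terminus is taken to follow the sense of induction established for styrene-type alkenes ((1S,2R)-cyclopropane). If the sense proves opposite, Rh2(S-DOSP)4 is used with no other change. Bicyclic compounds are named as bicyclo[5.3.0]decanes with the plan locants (ring fusion C1/C5).

**Step 1**
Reactants: 1 2-bromo-3-methylcyclopent-2-en-1-one; 2 ethylene glycol
Product: 3 6-bromo-7-methyl-1,4-dioxaspiro[4.4]non-6-ene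
Conditions: 2 (3 equiv), p-TsOH·H2O (5 mol %), benzene, reflux, Dean–Stark trap
Reagents that add atoms: ethylene glycol (2), OCCO
Why: acid-catalysed ketalisation of the α-bromo enone masks C4 as a temporary dioxolane and makes bromine–lithium exchange possible; no stereocentre is formed.

**Step 2**
Reactants: 3 6-bromo-7-methyl-1,4-dioxaspiro[4.4]non-6-ene; 4 dimethyl oxalate
Product: 6 methyl 2-(7-methyl-1,4-dioxaspiro[4.4]non-6-en-6-yl)-2-oxoacetate, via vinyllithium 5 (not isolated)
Conditions: n-BuLi (1.05 equiv), THF, −78 °C; inverse addition to 4 (3 equiv), THF, −78 °C; aq. NH4Cl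
Reagents that add atoms: dimethyl oxalate (4), COC(=O)C(=O)OC
Why: bromine–lithium exchange followed by acyl substitution on excess oxalate at low temperature, where the tetrahedral adduct persists and a single addition results, attaches C6 and the ester carbon to C5 as an α-keto ester.

**Step 3**
Reactants: 6 methyl 2-(7-methyl-1,4-dioxaspiro[4.4]non-6-en-6-yl)-2-oxoacetate; 7 p-toluenesulfonyl hydrazide
Product: 9 methyl 2-diazo-2-(7-methyl-1,4-dioxaspiro[4.4]non-6-en-6-yl)acetate, via tosylhydrazone 8 (not isolated)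
Conditions: 7 (1.1 equiv), MeOH, 45 °C; evaporate; DBU (1.5 equiv), CH2Cl2, 0 °C to rt; used at once
Reagents that add atoms: p-toluenesulfonyl hydrazide (7), Cc1ccc(cc1)S(=O)(=O)NN
Why: condensation of the activated ketone and base-induced loss of sulfinate (Bamford–Stevens type) is the standard route from α-keto esters to aryl- and vinyldiazoacetates.

**Step 4**
Reactants: 10 3-methylbut-2-enal (prenal); 11 tert-butyldimethylsilyl trifluoromethanesulfonate
Product: 12 (E)-tert-butyldimethyl[(3-methylbuta-1,3-dien-1-yl)oxy]silane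
Conditions: 11 (1.1 equiv), Et3N (1.5 equiv), Et2O, 0 °C to rt; distillation
Reagents that add atoms: tert-butyldimethylsilyl trifluoromethanesulfonate (11), CC(C)(C)[Si](C)(C)OS(=O)(=O)C(F)(F)F
Why: O-silylation and γ-deprotonation (vinylogous soft enolisation) of the s-trans enal should give the E dienol silyl ether, which carries C7, C8 with its methyl, C9 and the C10 oxygen.

**Step 5**
Reactants: 9 methyl 2-diazo-2-(7-methyl-1,4-dioxaspiro[4.4]non-6-en-6-yl)acetate; 12 (E)-tert-butyldimethyl[(3-methylbuta-1,3-dien-1-yl)oxy]silane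
Product: 14 methyl (1S,10R)-10-(tert-butyldimethylsilyloxy)-4,4-ethylenedioxy-1,8-dimethylbicyclo[5.3.0]deca-5,8-diene-6-carboxylate, via cis-divinylcyclopropane 13 (not isolated)
Conditions: 12 (4 equiv), Rh2(R-DOSP)4 = dirhodium tetrakis[(R)-N-(4-dodecylphenylsulfonyl)prolinate] (1 mol %), degassed hexanes, slow addition of 9 at −40 °C, then 23 °C; then 70 °C (PhMe, 100 °C if 13 persists)
Reagents that add atoms: diene 12, C=C(C)/C=C/O[Si](C)(C)C(C)(C)C
Why: The chiral divalent-rhodium carboxylate turns 9 into a donor/acceptor vinylcarbenoid (C6 carbene carbon, C5=C1 as donor) that cyclopropanates the terminal C7=C8 bond of 12, the nucleophilic and unhindered 1,1-disubstituted end, while the trans-disubstituted enol ether bond C9=C10 is left alone; the resulting cis-divinylcyclopropane 13 then undergoes a [3,3] (Cope) shift in the same flask that breaks C6–C8 and makes C1–C10. The closest known reaction type is the tandem cyclopropanation/Cope rearrangement of vinyldiazoacetates with dienes, a formal (4+3) cycloaddition. The transient three-membered ring is closed by (2+1) carbene transfer, and the seven-membered ring, the only ring of the skeleton formed here, by ring expansion of that cyclopropane through a boat [3,3] transition state with both alkenyl groups over the cyclopropane. The cyclopropane centres C6 (S) and C8 (R) are set by the catalyst (alkenyl substituent of the alkene syn to the carbenoid donor) and are relayed stereospecifically: in the boat the E substituents of the two termini, ring CH2 (C2) on C1 and the E-silyloxy group on C10, end up cis, so the new quaternary C1 is S and C10 is R with oxygen trans to the C1 methyl. The step needs site selectivity (secured by the polarisation and substitution pattern of the 1-silyloxy-3-methyldiene), cis selectivity and enantioselectivity in the cyclopropanation (catalyst), and a Cope shift that tolerates the Z methyl on C1 (driven by strain release); any Z dienol ether would give a doubly Z-substituted cyclopropane that does not rearrange and is removed.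

**Step 6**
Reactants: 14 methyl (1S,10R)-10-(tert-butyldimethylsilyloxy)-4,4-ethylenedioxy-1,8-dimethylbicyclo[5.3.0]deca-5,8-diene-6-carboxylate
Product: 15 (1S,10R)-10-(tert-butyldimethylsilyloxy)-4,4-ethylenedioxy-1,8-dimethylbicyclo[5.3.0]deca-5,8-diene-6-carboxylic acid
Conditions: LiOH·H2O (5 equiv), THF/MeOH/H2O (3:1:1), 60 °C; 1 M HCl to pH 4 at 0 °C
Reagents that add atoms: lithium hydroxide, [Li+].[OH-]
Why: saponification of the hindered conjugated methyl ester leaves the base-stable silyl ether and ketal untouched; C7 carries no hydrogen acidified by the carbonyl, so the skipped diene should not migrate.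

**Step 7**
Reactants: 15 (1S,10R)-10-(tert-butyldimethylsilyloxy)-4,4-ethylenedioxy-1,8-dimethylbicyclo[5.3.0]deca-5,8-diene-6-carboxylic acid
Product: 18 (1S,5S,10R)-10-(tert-butyldimethylsilyloxy)-4,4-ethylenedioxy-1,8-dimethylbicyclo[5.3.0]dec-8-en-6-one, via acyl azide 16 (not isolated), via vinyl isocyanate 17 (not isolated)
Conditions: (PhO)2P(O)N3 (1.2 equiv), Et3N (1.5 equiv), PhMe, 0 to 85 °C; then added to THF/H2O/AcOH (10:5:1), 23 to 40 °C
Reagents that add atoms: water, O; diphenylphosphoryl azide, [N-]=[N+]=NP(=O)(Oc1ccccc1)Oc1ccccc1 (its nitrogen is carried only by 16 and 17)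
Why: Curtius rearrangement of the α,β-unsaturated acyl azide and hydration/decarboxylation of the vinyl isocyanate excise the activating ester carbon as CO2 and leave the C6 ketone; C5 is set by protonation of the enamine on the α-face, anti to the pseudo-axial C1 methyl, as reagents add to steroidal 9(11)-alkenes, which should give the trans ring fusion.

**Step 8**
Reactants: 18 (1S,5S,10R)-10-(tert-butyldimethylsilyloxy)-4,4-ethylenedioxy-1,8-dimethylbicyclo[5.3.0]dec-8-en-6-one
Product: 19 (1S,5S,6S,10R)-10-(tert-butyldimethylsilyloxy)-4,4-ethylenedioxy-1,8-dimethylbicyclo[5.3.0]dec-8-en-6-ol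
Conditions: Li (6 equiv), NH3(l)/THF, EtOH (3 equiv), −78 °C, short contact; NH4Cl
Reagents that add atoms: none
Why: dissolving-metal ketone reduction passes through a ketyl/carbanion that is protonated to the more stable equatorial alcohol, here the 6α-alcohol cis to H5 and free of the 1,3-diaxial contact with the C1 methyl (the behaviour of 11-keto steroids, which give 11α-alcohols), whereas hydride reagents would be expected to give the axial epimer; the isolated alkene, silyl ether and ketal are inert.

**Step 9**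
Reactants: 19 (1S,5S,6S,10R)-10-(tert-butyldimethylsilyloxy)-4,4-ethylenedioxy-1,8-dimethylbicyclo[5.3.0]dec-8-en-6-ol
Product: 20 (1S,5S,6S,10R)-10-(tert-butyldimethylsilyloxy)-6-hydroxy-1,8-dimethylbicyclo[5.3.0]dec-8-en-4-one
Conditions: pyridinium p-toluenesulfonate (0.2 equiv), acetone/H2O (10:1), 50 °C
Reagents that add atoms: water, O
Why: mild acid-catalysed hydrolysis of the dioxolane frees the C4 ketone under buffered conditions in which the secondary silyl ether survives and neither enolisation at C5 nor β-elimination of the C6 hydroxyl should be significant.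

**Step 10**
Reactants: 20 (1S,5S,6S,10R)-10-(tert-butyldimethylsilyloxy)-6-hydroxy-1,8-dimethylbicyclo[5.3.0]dec-8-en-4-one; 21 isopropylmagnesium chloride
Product: 22 (1S,4R,5S,6S,10R)-10-(tert-butyldimethylsilyloxy)-4-isopropyl-1,8-dimethylbicyclo[5.3.0]dec-8-ene-4,6-diol
Conditions: LaCl3·2LiCl (1.5 equiv), THF, rt, 1 h; then 21 (4 equiv), −20 to 0 °C; aq. NH4Cl
Reagents that add atoms: isopropylmagnesium chloride (21), CC(C)[Mg]Cl
Why: lanthanide-promoted Grignard 1,2-addition suppresses enolisation and β-hydride reduction; after deprotonation of the C6 hydroxyl the nucleophile adds to the C4 ketone from the α-face, syn to H5 and anti to the axial C1 methyl and the C6 branch, which should give the 4β-hydroxy-4α-isopropyl (4R) centre.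

**Step 11**
Reactants: 22 (1S,4R,5S,6S,10R)-10-(tert-butyldimethylsilyloxy)-4-isopropyl-1,8-dimethylbicyclo[5.3.0]dec-8-ene-4,6-diol; 23 4-methoxybenzoyl chloride
Product: 24 (1S,4R,5S,6S,10R)-10-(tert-butyldimethylsilyloxy)-4-hydroxy-4-isopropyl-1,8-dimethylbicyclo[5.3.0]dec-8-en-6-yl 4-methoxybenzoate
Conditions: 23 (1.3 equiv), Et3N (2 equiv), 4-(dimethylamino)pyridine (0.1 equiv), CH2Cl2, 0 °C to rt
Reagents that add atoms: 4-methoxybenzoyl chloride (23), COc1ccc(cc1)C(Cl)=O
Why: nucleophile-catalysed acylation esterifies the secondary C6 hydroxyl with retention, while the tertiary C4 hydroxyl does not react.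

**Step 12**
Reactants: 24 (1S,4R,5S,6S,10R)-10-(tert-butyldimethylsilyloxy)-4-hydroxy-4-isopropyl-1,8-dimethylbicyclo[5.3.0]dec-8-en-6-yl 4-methoxybenzoate
Product: 25 (1S,4R,5S,6S,10R)-4,10-dihydroxy-4-isopropyl-1,8-dimethylbicyclo[5.3.0]dec-8-en-6-yl 4-methoxybenzoate
Conditions: Bu4NF (3 equiv), AcOH (3 equiv), THF, 23 to 45 °C
Reagents that add atoms: none
Why: fluoride-mediated desilylation frees the C10 hydroxyl, and the acetic acid buffer keeps the medium non-basic so that the anisoate neither migrates nor is cleaved.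

**Step 13**
Reactants: 25 (1S,4R,5S,6S,10R)-4,10-dihydroxy-4-isopropyl-1,8-dimethylbicyclo[5.3.0]dec-8-en-6-yl 4-methoxybenzoate; 26 angelic acid ((Z)-2-methylbut-2-enoic acid)
Product: 28 (1S,4R,5S,6S,10R)-4-hydroxy-4-isopropyl-1,8-dimethyl-10-[(Z)-2-methylbut-2-enoyloxy]bicyclo[5.3.0]dec-8-en-6-yl 4-methoxybenzoate, via mixed anhydride 27 (not isolated)
Conditions: 26 (3 equiv), 2,4,6-trichlorobenzoyl chloride (3 equiv), Et3N (3 equiv), PhMe, rt, 2 h; then 25, 80 °C, no nucleophilic catalyst
Reagents that add atoms: angelic acid (26), C/C=C(/C)C(=O)O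
Why: Yamaguchi esterification through the mixed anhydride without a nucleophilic catalyst is the protocol that preserves the Z geometry of the angeloyl group; only the secondary allylic C10 hydroxyl reacts, with retention, and the tertiary C4 hydroxyl stays free.

**Compound list**

1 | 2-bromo-3-methylcyclopent-2-en-1-one | O=C1CCC(C)=C1Br | starting material
2 | ethylene glycol | OCCO | starting material
3 | 6-bromo-7-methyl-1,4-dioxaspiro[4.4]non-6-ene | CC1=C(Br)C2(CC1)OCCO2 | intermediate
4 | dimethyl oxalate | COC(=O)C(=O)OC | starting material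
5 | (7-methyl-1,4-dioxaspiro[4.4]non-6-en-6-yl)lithium | CC1=C([Li])C2(CC1)OCCO2 | intermediate (not isolated)
6 | methyl 2-(7-methyl-1,4-dioxaspiro[4.4]non-6-en-6-yl)-2-oxoacetate | COC(=O)C(=O)C1=C(C)CCC12OCCO2 | intermediate
7 | p-toluenesulfonyl hydrazide | Cc1ccc(cc1)S(=O)(=O)NN | starting material
8 | tosylhydrazone of 6 | COC(=O)C(=NNS(=O)(=O)c1ccc(C)cc1)C1=C(C)CCC12OCCO2 | intermediate (not isolated)
9 | methyl 2-diazo-2-(7-methyl-1,4-dioxaspiro[4.4]non-6-en-6-yl)acetate | COC(=O)C(=[N+]=[N-])C1=C(C)CCC12OCCO2 | intermediate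
10 | 3-methylbut-2-enal | CC(C)=CC=O | starting material
11 | tert-butyldimethylsilyl trifluoromethanesulfonate | CC(C)(C)[Si](C)(C)OS(=O)(=O)C(F)(F)F | starting material
12 | (E)-tert-butyldimethyl[(3-methylbuta-1,3-dien-1-yl)oxy]silane | C=C(C)/C=C/O[Si](C)(C)C(C)(C)C | intermediate
13 | methyl (1S,2R)-2-[(E)-2-(tert-butyldimethylsilyloxy)ethenyl]-2-methyl-1-(7-methyl-1,4-dioxaspiro[4.4]non-6-en-6-yl)cyclopropane-1-carboxylate | COC(=O)[C@@]1(C2=C(C)CCC23OCCO3)C[C@]1(C)/C=C/O[Si](C)(C)C(C)(C)C | intermediate (not isolated)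
14 | methyl (1S,10R)-10-(tert-butyldimethylsilyloxy)-4,4-ethylenedioxy-1,8-dimethylbicyclo[5.3.0]deca-5,8-diene-6-carboxylate | CC(C)(C)[Si](C)(C)O[C@@H]1C=C(C)CC(C(=O)OC)=C2[C@]1(C)CCC23OCCO3 | intermediate
15 | (1S,10R)-10-(tert-butyldimethylsilyloxy)-4,4-ethylenedioxy-1,8-dimethylbicyclo[5.3.0]deca-5,8-diene-6-carboxylic acid | CC(C)(C)[Si](C)(C)O[C@@H]1C=C(C)CC(C(=O)O)=C2[C@]1(C)CCC23OCCO3 | intermediate
16 | acyl azide of 15 | CC(C)(C)[Si](C)(C)O[C@@H]1C=C(C)CC(C(=O)N=[N+]=[N-])=C2[C@]1(C)CCC23OCCO3 | intermediate (not isolated)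
17 | C6 vinyl isocyanate | CC(C)(C)[Si](C)(C)O[C@@H]1C=C(C)CC(N=C=O)=C2[C@]1(C)CCC23OCCO3 | intermediate (not isolated)
18 | (1S,5S,10R)-10-(tert-butyldimethylsilyloxy)-4,4-ethylenedioxy-1,8-dimethylbicyclo[5.3.0]dec-8-en-6-one (trans-fused) | CC(C)(C)[Si](C)(C)O[C@@H]1C=C(C)CC(=O)[C@@H]2[C@]1(C)CCC23OCCO3 | intermediate
19 | (1S,5S,6S,10R)-10-(tert-butyldimethylsilyloxy)-4,4-ethylenedioxy-1,8-dimethylbicyclo[5.3.0]dec-8-en-6-ol | CC(C)(C)[Si](C)(C)O[C@@H]1C=C(C)C[C@H](O)[C@@H]2[C@]1(C)CCC23OCCO3 | intermediate
20 | (1S,5S,6S,10R)-10-(tert-butyldimethylsilyloxy)-6-hydroxy-1,8-dimethylbicyclo[5.3.0]dec-8-en-4-one | CC(C)(C)[Si](C)(C)O[C@@H]1C=C(C)C[C@H](O)[C@@H]2[C@]1(C)CCC2=O | intermediate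
21 | isopropylmagnesium chloride | CC(C)[Mg]Cl | starting material
22 | (1S,4R,5S,6S,10R)-10-(tert-butyldimethylsilyloxy)-4-isopropyl-1,8-dimethylbicyclo[5.3.0]dec-8-ene-4,6-diol | CC(C)(C)[Si](C)(C)O[C@@H]1C=C(C)C[C@H](O)[C@@H]2[C@]1(C)CC[C@@]2(O)C(C)C | intermediate
23 | 4-methoxybenzoyl chloride | COc1ccc(cc1)C(Cl)=O | starting material
24 | (1S,4R,5S,6S,10R)-10-(tert-butyldimethylsilyloxy)-4-hydroxy-4-isopropyl-1,8-dimethylbicyclo[5.3.0]dec-8-en-6-yl 4-methoxybenzoate | CC(C)(C)[Si](C)(C)O[C@@H]1C=C(C)C[C@H](OC(=O)c2ccc(OC)cc2)[C@@H]2[C@]1(C)CC[C@@]2(O)C(C)C | intermediate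
25 | (1S,4R,5S,6S,10R)-4,10-dihydroxy-4-isopropyl-1,8-dimethylbicyclo[5.3.0]dec-8-en-6-yl 4-methoxybenzoate | O[C@@H]1C=C(C)C[C@H](OC(=O)c2ccc(OC)cc2)[C@@H]2[C@]1(C)CC[C@@]2(O)C(C)C | intermediate
26 | angelic acid | C/C=C(/C)C(=O)O | starting material
27 | angelic 2,4,6-trichlorobenzoic anhydride | C/C=C(/C)C(=O)OC(=O)c1c(Cl)cc(Cl)cc1Cl | intermediate (not isolated)
28 | (1S,4R,5S,6S,10R)-4-hydroxy-4-isopropyl-1,8-dimethyl-10-[(Z)-2-methylbut-2-enoyloxy]bicyclo[5.3.0]dec-8-en-6-yl 4-methoxybenzoate | C/C=C(/C)C(=O)O[C@@H]1C=C(C)C[C@H](OC(=O)c2ccc(OC)cc2)[C@@H]2[C@]1(C)CC[C@@]2(O)C(C)C | target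

**Step count**

Total steps: 13. Longest linear sequence: 12 (steps 1, 2, 3, 5 to 13); step 4 is a one-step branch.

**Steps most likely to fail**

Step 5. The hindered carbenoid may be lost to intramolecular C–H insertion into the dioxolane CH2 groups. The cyclopropanation may place the two alkenyl groups trans, which blocks the Cope shift and erodes enantiopurity if the cyclopropane has to be equilibrated thermally. The Cope shift may also stall because of the Z methyl on C1.

Fallback, from 5 back to 18: the carbene is made stoichiometrically as a Fischer alkoxycarbene, which already carries the C6 oxygen.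
- Vinyllithium 5 is added to Cr(CO)6 (THF, −78 to 0 °C) to give the lithium acylpentacarbonylchromate F1.
- O-acylation with AcBr (CH2Cl2, −40 °C) gives the acetoxycarbene complex F2, and alcoholysis with (−)-menthol gives the menthyloxy(alkenyl)carbene complex F3.
- Heating F3 with diene 12 (THF, 80 °C, sealed, CO 1 atm) should cyclopropanate C7=C8 and, after Cope rearrangement, give the menthyl enol ether F4. Any trans-cyclopropane funnels into the cis isomer by thermal epimerisation.
- F4 is separated from its (1R,10S) diastereomer by chromatography; the menthyl group is the resolving handle.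
- Mild hydrolysis (oxalic acid, wet THF) then gives ketone 18 directly, so steps 6 and 7 are not needed.

Step 7. The enamine may be protonated at C5 from the β-face, or the ketone may enolise later, giving the cis ring fusion. The C8=C9 bond may migrate into conjugation with the new ketone, and the isocyanate may be consumed as ureas.

Fallback, from 14 back to 18: C5 is set before any C6 carbonyl exists.
- Conjugate reduction of enoate 14 with nickel boride (NiCl2·6H2O, NaBH4, MeOH, 0 °C) delivers hydrogen to C5 from the face anti to the C1 methyl and gives the saturated ester F5 (C6 epimers, both usable).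
- Enolate hydroxylation (LDA, THF, −78 °C; 3-phenyl-2-(phenylsulfonyl)oxaziridine) gives the α-hydroxy ester F6.
- LiAlH4 gives the 1,2-diol F7, and NaIO4 (THF/H2O, pH 7) cleaves the glycol to ketone 18 under neutral conditions that leave C5 and the C8=C9 bond alone.

Step 10. The basic Grignard reagent may enolise the cyclopentanone (epimerisation at C5, retro-aldol of the β-alkoxide), and β-hydride transfer may reduce the ketone instead of adding to it.

Fallback, from 20 back to 22: an sp2 nucleophile without β-hydrogen is used.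
- Isopropenylmagnesium bromide with anhydrous CeCl3 (THF, −78 °C) adds to the C4 ketone from the same α-face and gives the isopropenyl carbinol F8.
- Hydrogenation of the 1,1-disubstituted alkene with RhCl(PPh3)3 (H2 1 atm, benzene), which leaves the trisubstituted C8=C9 bond, then gives 22.

**Further compounds**

F1 | step 5 | lithium pentacarbonyl[(7-methyl-1,4-dioxaspiro[4.4]non-6-en-6-yl)oxidomethylidene]chromate | [Li+].[O-]C(=[Cr](=C=O)(=C=O)(=C=O)(=C=O)=C=O)C1=C(C)CCC12OCCO2
F2 | step 5 | pentacarbonyl[acetoxy(7-methyl-1,4-dioxaspiro[4.4]non-6-en-6-yl)methylidene]chromium | CC(=O)OC(=[Cr](=C=O)(=C=O)(=C=O)(=C=O)=C=O)C1=C(C)CCC12OCCO2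
F3 | step 5 | pentacarbonyl[(1R,2S,5R)-menthyloxy(7-methyl-1,4-dioxaspiro[4.4]non-6-en-6-yl)methylidene]chromium | O=C=[Cr](=C=O)(=C=O)(=C=O)(=C=O)=C(O[C@@H]1C[C@H](C)CC[C@H]1C(C)C)C1=C(C)CCC12OCCO2
F4 | step 5 | (1S,10R)-10-(tert-butyldimethylsilyloxy)-4,4-ethylenedioxy-6-[(1R,2S,5R)-menthyloxy]-1,8-dimethylbicyclo[5.3.0]deca-5,8-diene | CC(C)(C)[Si](C)(C)O[C@@H]1C=C(C)CC(O[C@@H]3C[C@H](C)CC[C@H]3C(C)C)=C2[C@]1(C)CCC24OCCO4
F5 | step 7 | methyl 10-(tert-butyldimethylsilyloxy)-4,4-ethylenedioxy-1,8-dimethylbicyclo[5.3.0]dec-8-ene-6-carboxylate (trans-fused, C1/C5/C10 as in 18, C6 epimers) | CC(C)(C)[Si](C)(C)O[C@@H]1C=C(C)CC(C(=O)OC)[C@@H]2[C@]1(C)CCC23OCCO3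
F6 | step 7 | methyl 10-(tert-butyldimethylsilyloxy)-4,4-ethylenedioxy-6-hydroxy-1,8-dimethylbicyclo[5.3.0]dec-8-ene-6-carboxylate (C6 epimers) | CC(C)(C)[Si](C)(C)O[C@@H]1C=C(C)CC(O)(C(=O)OC)[C@@H]2[C@]1(C)CCC23OCCO3
F7 | step 7 | 10-(tert-butyldimethylsilyloxy)-4,4-ethylenedioxy-6-(hydroxymethyl)-1,8-dimethylbicyclo[5.3.0]dec-8-en-6-ol (C6 epimers) | CC(C)(C)[Si](C)(C)O[C@@H]1C=C(C)CC(O)(CO)[C@@H]2[C@]1(C)CCC23OCCO3
F8 | step 10 | 10-(tert-butyldimethylsilyloxy)-1,8-dimethyl-4-(prop-1-en-2-yl)bicyclo[5.3.0]dec-8-ene-4,6-diol (configuration as in 22) | CC(C)(C)[Si](C)(C)O[C@@H]1C=C(C)C[C@H](O)[C@@H]2[C@]1(C)CC[C@@]2(O)C(C)=C
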